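## The problem

Compound 21 is the 9-O-stearate of (7S,8R,8′R)-lariciresinol. It is a tetrahydrofuran (O1, C2–C5) with a guaiacyl ring on C2, a stearoyloxymethyl arm (C9) on C3 and a guaiacylmethyl arm (C7′) on C4. The three contiguous stereocentres are C2 (S), C3 (R) and C4 (R): the aryl group is trans to the C9 arm, and the C9 and C7′ arms are cis. The cis relationship at C3/C4 is the less stable one, so it has to be built deliberately and must not sit next to an enolisable carbonyl under equilibrating conditions. C3 and C4 can be set together if they begin as the two carbons of a cis alkene, and a stereocentre next to that alkene can then choose the face. C2 is a benzylic ether carbon and is the only centre that can be lost by ionisation. The C2–O1 bond is the fragile point: it belongs to a p-oxygenated benzylic ether and is threatened by strong acid (epimerisation, Friedel–Crafts closure onto the C7′ aryl ring) and by prolonged hydrogenolysis. At the end, two free phenols must coexist with a base-labile long-chain ester, so the acylation has to tell a primary alcohol from phenols. The enabling feature is that C2–O1–C5 is a C–O–C triad beside the two-carbon unit C3–C4 with cis arms. The ring is therefore the (3+2) adduct of an aryl carbonyl ylide and a cis alkene, and both arms can come from one butenolide whose carbonyl becomes C9 and whose acetal carbon becomes C7′.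

## Retrosynthesis

**Ester C9–O.** Target 21 is cut at the stearate C–O bond to lariciresinol 20 and an activated stearic acid. Acylating last with a lipase uses the enzyme's preference for a primary aliphatic hydroxyl over phenols. The neighbouring option, acylation before phenol deprotection, would cost an extra protecting-group step. The forward step must leave both phenols free.

**C9 oxidation level.** Alcohol 20 is traced to carboxylic acid 19. No bond of the skeleton is cut. An acid at C9 is what a lactone carbonyl delivers after the other lactone bond is broken, and borane reduces an acid beside phenols, ethers and arenes.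

**C7′–O and the O-benzyl groups.** Acid 19 is traced to the cis-fused diaryl lactone 18 by reconnecting the carboxyl oxygen to C7′ and benzylating both phenols. One hydrogenolysis then has to cleave three benzylic C–O bonds and spare a fourth, C2–O1. This is preferred to a radical or ionic deoxygenation of an open benzylic alcohol because it needs no derivatisation.

**C7′–aryl.** Lactone 18 is cut at the C7′–aryl bond to hydroxy lactone 13, a masked aldehyde acid, and aryl bromide 15 through its Grignard reagent 16. This places the second aryl ring on a carbon that is already at the aldehyde level. The forward addition only has to be faster than epimerisation of C4 next to the transient aldehyde.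

**Auxiliary.** Hydroxy lactone 13 comes from the menthyl acetal 12 by hydrolysis. The acetal oxygen carries the only external source of chirality, (+)-menthol 7, which is released for recovery.

**C2–C3 and C4–C5 (key cut).** Adduct 12 is cut across both C–C bonds that join the C–O–C triad to the C3–C4 unit. This gives carbonyl ylide 11, drawn from bis(silylmethyl) acetal 3, and butenolide 9. The other ring cuts (C3–C4 by radical closure, O1–C2 by etherification) each leave one or two stereocentres to a later, separately controlled step. This cut removes the ring and three stereocentres at once and leaves two achiral or auxiliary-bearing pieces of about ten heavy atoms each. It asks the forward reaction for three things: attack anti to the menthyloxy group, the CH2 terminus on the β-carbon, and the aryl group exo.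

**Pieces.** Acetal 3 is cut at its two C–O bonds to O-benzylvanillin 1 and (trimethylsilyl)methanol 2. Butenolide 9 is cut at the acetal C–O bond to hydroxybutenolide 6 and (+)-menthol 7, and 6 comes from furfural 4 by photo-oxygenation. Aryl bromide 15 is the benzyl ether of 4-bromo-2-methoxyphenol 14.

## Roads not taken

**Alternative 1:** The cut is made at C3–C4 and at C7′–aryl. Forward, the open-chain iodide A2 (an O-allyl ether with iodine on C3 and the stearate already on C9) would be treated with NiBr2, a terpyridine ligand and the arylzinc iodide A3. The C3 radical closes 5-exo onto the allyl group and the C7′ radical is arylated on nickel, giving the bis-acetate A1, one selective aryl-ester cleavage from 21.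
- Merits: ring and C7′–aryl bond form in one step, the endgame is the shortest of all, and C7′ never carries an oxygen. On this last point it is better than the chosen plan, which must hydrogenolyse beside a benzylic ether.
- Weak points: only C2 exists before the key step and must control C3 and C4 through the conformation of a radical cyclisation. The 2,3-trans outcome is likely, but 3,4-cis rests on a modest cis preference, so diastereomer mixtures are to be expected. The C3 radical or its organonickel form has oxygen on both β-carbons, which invites β-elimination or direct arylation at C3. A2 also needs its own enantioselective synthesis.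
- Comparison: the chosen plan is longer after the key step, but C3 and C4 are fixed by a rigid cis alkene and a neighbouring auxiliary centre, not by a flexible transition state.

**Alternative 2:** The cut is made at the bond between the benzylic carbon of the ring aryl arm and C3, and at C4–C7′. Forward, the lithiated dithiane A6 adds to the β-carbon of the enantiomeric butenolide A5 and the enolate is trapped with benzyl bromide A7, giving the trans,trans lactone A4. No ring is closed.
- Merits: this three-component coupling is the best-established chemistry of 5-menthyloxybutenolides. It installs both aryl groups and sets the C3 and C4 centres with full auxiliary control, and C7′ arrives as CH2, so no deoxygenation is needed. In reliability of the key step it is ahead of the chosen plan.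
- Weak points: the tetrahydrofuran and C2 are still missing after the key step. Lactone and acetal reduction, dithiane removal, ketone reduction and an acid-mediated etherification must follow. C2 is then set late by a benzylic cation in a molecule that already carries the nucleophilic C7′ aryl ring.
- Comparison: overall length is similar. The chosen plan offers ring closure and all three stereocentres in a single step and no late cationic step at C2.

Key step: step 4

Remark on the chemistry: lignan locants are used for the arms (C9 on C3, C7′ on C4). Compounds 13, 17 and 18 are carried as mixtures at C7′, because that carbon ends as CH2.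

## Route

Step 1
Reactants: 1 4-(benzyloxy)-3-methoxybenzaldehyde; 2 (trimethylsilyl)methanol
Product: 3 4-(benzyloxy)-3-methoxybenzaldehyde bis[(trimethylsilyl)methyl] acetal
Conditions: 2 (2.5 equiv), p-TsOH·H2O (cat.), benzene, reflux, Dean–Stark; Et3N quench
Reagents that add atoms: none
Why: Acid-catalysed acetalisation driven by azeotropic removal of water; the primary α-silyl alcohol behaves as an ordinary primary alcohol, and the benzyl ether and C–Si bonds tolerate catalytic sulfonic acid. No stereocentre is formed.

Step 2
Reactants: 4 furfural
Product: 6 5-hydroxyfuran-2(5H)-one, via furfural endoperoxide 5 (not isolated)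
Conditions: O2, rose bengal (cat.), MeOH, visible light, rt
Reagents that add atoms: dioxygen, O=O
Why: Schenck-type dye-sensitised photo-oxygenation: singlet oxygen adds 4+2 across the furan to give endoperoxide 5, and methanol-assisted fragmentation expels the formyl carbon as methyl formate, leaving the hydroxybutenolide. The hemiacetal carbon is racemic and is reset in step 3.

Step 3
Reactants: 6 5-hydroxyfuran-2(5H)-one; 7 (+)-menthol
Product: 9 (5S)-5-[(1S,2R,5S)-menthyloxy]furan-2(5H)-one, via C5-epimeric menthyl acetal 8 (not isolated)
Conditions: p-TsOH·H2O (cat.), benzene, reflux, Dean–Stark; crystallisation from petroleum ether at −20 °C; mother liquor re-equilibrated with acid and recrystallised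
Reagents that add atoms: none
Why: Acid-catalysed acetalisation of the pseudo-acid gives both C5 epimers 8 and 9; only 9 should crystallise, and 8 returns to the equilibrium through the acyloxocarbenium ion, so a crystallisation-induced diastereomer transformation channels the material into the (5S) acetal. The C5 centre is thus set by the chirality of (+)-menthol and lattice selection, the established behaviour of 5-menthyloxybutenolides.

Step 4
Reactants: 3 4-(benzyloxy)-3-methoxybenzaldehyde bis[(trimethylsilyl)methyl] acetal; 9 (5S)-5-[(1S,2R,5S)-menthyloxy]furan-2(5H)-one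
Product: 12 (3S,3aR,6S,6aS)-6-[4-(benzyloxy)-3-methoxyphenyl]-3-[(1S,2R,5S)-menthyloxy]tetrahydro-1H,3H-furo[3,4-c]furan-1-one, via α-chloro ether 10 (not isolated), via carbonyl ylide 11 (not isolated)
Conditions: 3 (1.5 equiv), AcCl, SOCl2 (cat.), CH2Cl2, 0 °C to rt, then evaporation; the residue added slowly to 9 and CsF (4 equiv), MeCN, rt
Reagents that add atoms: none
Why: Acetyl chloride converts acetal 3 into α-chloro ether 10, whose ionised form loses its silyl group to fluoride (silicon-based 1,3-elimination) and releases the non-stabilised carbonyl ylide 11, C2=O1(+)–C5H2(−); the closest known reaction type is the fluoride-induced generation of such ylides from α-chloroalkyl silylmethyl ethers and their (3+2) cycloaddition to acrylates, maleates and other electron-poor alkenes, here applied to an α,β-unsaturated lactone. The ylide adds to the C=C of 9 in a concerted suprafacial 4π+2π cycloaddition, so the tetrahydrofuran closes by forming C2–C3 and C4–C5 in the same step and is necessarily cis-fused to the lactone. C3 and C4 are set by the C5 acetal centre of 9: the menthyloxy group blocks one face and the dipole should add anti to it, as other 1,3-dipoles, dienes and nucleophiles do with this butenolide, and the cis alkene makes the C9 and C7′ arms cis. The regiochemistry needed is CH2 terminus on the β-carbon: the donor aryl group stabilises the cationic end, so the CH2 end carries the carbanion character and the larger HOMO coefficient and attacks the β-carbon, which is also the less crowded pairing beside the acetal carbon. C2 is set by placement of the aryl group exo, away from the lactone ring on the convex face, which gives 2,3-trans; this is the selectivity least secured by the substrate, and the menthyl group makes any C2 epimer or regioisomer a separable diastereomer. Benzyl ether, lactone and acetal should tolerate CsF in MeCN, and the excess of 10 compensates for ylide lost to oxirane closure or dimerisation.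

Step 5
Reactants: 12 (3S,3aR,6S,6aS)-6-[4-(benzyloxy)-3-methoxyphenyl]-3-[(1S,2R,5S)-menthyloxy]tetrahydro-1H,3H-furo[3,4-c]furan-1-one
Product: 13 (3aR,6S,6aS)-6-[4-(benzyloxy)-3-methoxyphenyl]-3-hydroxytetrahydro-1H,3H-furo[3,4-c]furan-1-one (both C3 anomers)
Conditions: 2 M aq. HCl–1,4-dioxane (1:3), 50 °C
Reagents that add atoms: water, O
Why: Specific-acid hydrolysis of the lactone acetal through the acyloxocarbenium ion releases (+)-menthol for recovery; the product stays closed as the hydroxy lactone, so C4 never sits beside a free aldehyde and cannot epimerise, and the C2–O1 ether is deactivated towards ionisation by the carbonyl on C3. C2, C3 and C4 are untouched; the hemiacetal carbon forms as a mixture of no consequence.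

Step 6
Reactants: 14 4-bromo-2-methoxyphenol
Product: 15 1-(benzyloxy)-4-bromo-2-methoxybenzene
Conditions: BnBr, K2CO3, DMF, rt
Reagents that add atoms: benzyl bromide, BrCc1ccccc1
Why: Williamson ether synthesis on a phenoxide with a reactive benzylic halide; the aryl bromide is inert under these conditions.

Step 7
Reactants: 13 (3aR,6S,6aS)-6-[4-(benzyloxy)-3-methoxyphenyl]-3-hydroxytetrahydro-1H,3H-furo[3,4-c]furan-1-one; 15 1-(benzyloxy)-4-bromo-2-methoxybenzene
Product: 18 (3aR,6S,6aS)-3,6-bis[4-(benzyloxy)-3-methoxyphenyl]tetrahydro-1H,3H-furo[3,4-c]furan-1-one (both C3 epimers), via arylmagnesium bromide 16 (not isolated), via hydroxy acid 17 (not isolated)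
Conditions: 15, Mg, THF, rt; the resulting 16 (3 equiv) added to 13, THF, −78 to 0 °C; then 1 M HCl, rt
Reagents that add atoms: none
Why: Grignard addition to a pseudo-acid: the first equivalent of 16 deprotonates the lactol and unmasks the aldehyde carboxylate, the second adds to the aldehyde while the carboxylate is inert, and acidification closes hydroxy acid 17 to the γ-lactone because C9 and C7′ are cis. The new C7′ centre is not controlled and need not be, since it becomes CH2 in step 8; low temperature keeps the transient aldehyde from epimerising C4.

Step 8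
Reactants: 18 (3aR,6S,6aS)-3,6-bis[4-(benzyloxy)-3-methoxyphenyl]tetrahydro-1H,3H-furo[3,4-c]furan-1-one
Product: 19 (2S,3S,4R)-2-(4-hydroxy-3-methoxyphenyl)-4-(4-hydroxy-3-methoxybenzyl)oxolane-3-carboxylic acid
Conditions: H2 (1 atm), Pd/C (10 wt% Pd), EtOAc–EtOH (1:1), rt, stopped after uptake of three equivalents of H2
Reagents that add atoms: none
Why: Heterogeneous hydrogenolysis of benzylic C–O bonds: the two aryl benzyl ethers and the lactone C7′–O bond, which is benzylic and has a carboxylate leaving group, should be cleaved under neutral conditions, whereas C2–O1 is a benzylic alkyl ether with a poor leaving group and reacts more slowly. C7′ becomes CH2, which erases the mixture carried from step 7; C2, C3 and C4 are not touched.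

Step 9
Reactants: 19 (2S,3S,4R)-2-(4-hydroxy-3-methoxyphenyl)-4-(4-hydroxy-3-methoxybenzyl)oxolane-3-carboxylic acid
Product: 20 (7S,8R,8′R)-lariciresinol, [(2S,3R,4R)-2-(4-hydroxy-3-methoxyphenyl)-4-(4-hydroxy-3-methoxybenzyl)oxolan-3-yl]methanol
Conditions: BH3·THF (5 equiv), THF, 0 °C to rt; MeOH quench
Reagents that add atoms: none
Why: Borane reduces the carboxylic acid through an acyloxyborane much faster than it attacks ethers or arenes; the phenols only form aryl borates that methanol cleaves on work-up. The non-basic conditions leave C3, which is α to the carboxyl group, unepimerised.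

Step 10
Reactants: 20 (7S,8R,8′R)-lariciresinol
Product: 21 [(2S,3R,4R)-2-(4-hydroxy-3-methoxyphenyl)-4-(4-hydroxy-3-methoxybenzyl)oxolan-3-yl]methyl octadecanoate (CNP0168412.1)
Conditions: vinyl stearate (3 equiv), Novozym 435 (immobilised Candida antarctica lipase B), t-BuOMe–THF (4:1), 4 Å MS, 45 °C
Reagents that add atoms: vinyl stearate, CCCCCCCCCCCCCCCCCC(=O)OC=C
Why: Lipase-catalysed irreversible transesterification: the acyl-enzyme formed from vinyl stearate transfers the stearoyl group to the primary aliphatic hydroxyl, phenolic hydroxyls are not accepted as nucleophiles by this enzyme class, and the released vinyl alcohol tautomerises to acetaldehyde. No stereocentre is affected and no protecting group is needed.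

## Compound list

1 | 4-(benzyloxy)-3-methoxybenzaldehyde (O-benzylvanillin) | COc1cc(C=O)ccc1OCc1ccccc1 | starting material
2 | (trimethylsilyl)methanol | C[Si](C)(C)CO | starting material
3 | 4-(benzyloxy)-3-methoxybenzaldehyde bis[(trimethylsilyl)methyl] acetal | COc1cc(C(OC[Si](C)(C)C)OC[Si](C)(C)C)ccc1OCc1ccccc1 | intermediate
4 | furfural | O=Cc1ccco1 | starting material
5 | furfural endoperoxide, 2,3,7-trioxabicyclo[2.2.1]hept-5-ene-1-carbaldehyde | O=CC12OOC(C=C1)O2 | intermediate (not isolated)
6 | 5-hydroxyfuran-2(5H)-one (racemic) | O=C1C=CC(O)O1 | intermediate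
7 | (+)-menthol, (1S,2R,5S)-2-isopropyl-5-methylcyclohexanol | CC(C)[C@H]1CC[C@H](C)C[C@@H]1O | starting material
8 | (5R)-5-[(1S,2R,5S)-menthyloxy]furan-2(5H)-one (C5 epimer of 9) | O=C1C=C[C@H](O[C@H]2C[C@@H](C)CC[C@@H]2C(C)C)O1 | intermediate (not isolated)
9 | (5S)-5-[(1S,2R,5S)-menthyloxy]furan-2(5H)-one | O=C1C=C[C@@H](O[C@H]2C[C@@H](C)CC[C@@H]2C(C)C)O1 | intermediate
10 | α-chloro ether, 1-(benzyloxy)-4-{chloro[(trimethylsilyl)methoxy]methyl}-2-methoxybenzene | COc1cc(C(Cl)OC[Si](C)(C)C)ccc1OCc1ccccc1 | intermediate (not isolated)
11 | carbonyl ylide, [4-(benzyloxy)-3-methoxybenzylidene]oxonium methylide | COc1cc(C=[O+][CH2-])ccc1OCc1ccccc1 | intermediate (not isolated)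
12 | (3S,3aR,6S,6aS)-6-[4-(benzyloxy)-3-methoxyphenyl]-3-[(1S,2R,5S)-menthyloxy]tetrahydro-1H,3H-furo[3,4-c]furan-1-one | O=C1O[C@H](O[C@H]2C[C@@H](C)CC[C@@H]2C(C)C)[C@H]2CO[C@H](c3ccc(OCc4ccccc4)c(OC)c3)[C@@H]12 | intermediate
13 | (3aR,6S,6aS)-6-[4-(benzyloxy)-3-methoxyphenyl]-3-hydroxytetrahydro-1H,3H-furo[3,4-c]furan-1-one (both C3 anomers) | O=C1OC(O)[C@H]2CO[C@H](c3ccc(OCc4ccccc4)c(OC)c3)[C@@H]12 | intermediate
14 | 4-bromo-2-methoxyphenol | COc1cc(Br)ccc1O | starting material
15 | 1-(benzyloxy)-4-bromo-2-methoxybenzene | COc1cc(Br)ccc1OCc1ccccc1 | intermediate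
16 | [4-(benzyloxy)-3-methoxyphenyl]magnesium bromide | COc1cc([Mg]Br)ccc1OCc1ccccc1 | intermediate (not isolated)
17 | (2S,3S,4R)-2-[4-(benzyloxy)-3-methoxyphenyl]-4-{[4-(benzyloxy)-3-methoxyphenyl](hydroxy)methyl}oxolane-3-carboxylic acid (both carbinol epimers; present as its magnesium salt) | OC(c1ccc(OCc2ccccc2)c(OC)c1)[C@H]1CO[C@H](c2ccc(OCc3ccccc3)c(OC)c2)[C@H]1C(=O)O | intermediate (not isolated)
18 | (3aR,6S,6aS)-3,6-bis[4-(benzyloxy)-3-methoxyphenyl]tetrahydro-1H,3H-furo[3,4-c]furan-1-one (both C3 epimers) | O=C1OC(c2ccc(OCc3ccccc3)c(OC)c2)[C@H]2CO[C@H](c3ccc(OCc4ccccc4)c(OC)c3)[C@@H]12 | intermediate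
19 | (2S,3S,4R)-2-(4-hydroxy-3-methoxyphenyl)-4-(4-hydroxy-3-methoxybenzyl)oxolane-3-carboxylic acid | O=C(O)[C@H]1[C@@H](Cc2ccc(O)c(OC)c2)CO[C@@H]1c1ccc(O)c(OC)c1 | intermediate
20 | (7S,8R,8′R)-lariciresinol, [(2S,3R,4R)-2-(4-hydroxy-3-methoxyphenyl)-4-(4-hydroxy-3-methoxybenzyl)oxolan-3-yl]methanol | OC[C@H]1[C@@H](Cc2ccc(O)c(OC)c2)CO[C@@H]1c1ccc(O)c(OC)c1 | intermediate
21 | [(2S,3R,4R)-2-(4-hydroxy-3-methoxyphenyl)-4-(4-hydroxy-3-methoxybenzyl)oxolan-3-yl]methyl octadecanoate (CNP0168412.1) | CCCCCCCCCCCCCCCCCC(=O)OC[C@H]1[C@@H](Cc2ccc(O)c(OC)c2)CO[C@@H]1c1ccc(O)c(OC)c1 | target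

## Step count and risk

Total: 10 steps. Longest linear sequence: 8 steps (4 → 6 → 9 → 12 → 13 → 18 → 19 → 20 → 21; steps 2, 3, 4, 5, 7, 8, 9, 10).

**Step 4 (key step).** This ylide has not been paired with a 5-alkoxybutenolide. The facial course (anti to the menthyloxy group) is the best-secured element. The most likely failure is incomplete exo placement of the aryl group, because an endo transition state with the aryl ring under the lactone carbonyl is not strongly penalised; this would give a mixture at C2. Second is partial reversal of regiochemistry, and third is loss of the ylide to oxirane closure or dimerisation before it meets the alkene.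
Fallback: C2 is set under thermodynamic instead of kinetic control. The route sets out again from 3 and 9 and runs the cycloaddition without regard to exo selectivity. The endo-aryl adduct, (3S,3aR,6R,6aS)-6-[4-(benzyloxy)-3-methoxyphenyl]-3-[(1S,2R,5S)-menthyloxy]tetrahydro-1H,3H-furo[3,4-c]furan-1-one F1, is separated and treated with catalytic BF3·OEt2 in CH2Cl2 at low temperature. Reversible ionisation of the p-alkoxybenzylic C2–O1 bond and reclosure by the tethered C5 oxygen interconvert the C2 epimers. The exo isomer is removed and the remainder recycled, and the sequence returns to the route at 12. Scrambling at the acetal carbon during this treatment is harmless because that centre is destroyed in step 5. A wholesale reversal of regiochemistry could not be repaired within this disconnection and would call for the dithiane route to A4.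

**Step 8.** The likely failure is over-reduction: further hydrogenolysis of C2–O1 once the phenol para to it is free, opening the tetrahydrofuran, or the opposite, a lactone C–O bond that lags behind the debenzylation.
Fallback: radical deoxygenation replaces hydrogenolysis at C7′. It sets out from 18. LiAlH4 in THF reduces the lactone to the diol {(2S,3R,4R)-2-[4-(benzyloxy)-3-methoxyphenyl]-4-{[4-(benzyloxy)-3-methoxyphenyl](hydroxy)methyl}oxolan-3-yl}methanol F3. Stearoyl chloride and 2,4,6-collidine at −40 °C acylate the primary hydroxyl selectively to the mono-stearate F4. 1,1′-Thiocarbonyldiimidazole converts the benzylic alcohol into the imidazole-1-carbothioate F5, and Bu3SnH with AIBN in toluene at 80 °C (Barton–McCombie deoxygenation) gives the O,O′-dibenzyl ether of the target, F6. A brief hydrogenolysis of the two aryl benzyl ethers (H2, Pd/C, EtOAc) then returns to the route at 21, bypassing 19 and 20.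

**Step 5.** The likely failure is ionisation of C2–O1 under the acid needed for a sluggish acylal-type acetal, which would erode C2, or incomplete release of menthol.
Fallback: the auxiliary is removed by aminolysis instead of hydrolysis. It sets out from 12. Me3Al and MeNH(OMe)·HCl in CH2Cl2 open the lactone at C9, and the hemiacetal left at C7′ collapses on work-up with loss of menthol to the aldehyde amide (2S,3S,4R)-2-[4-(benzyloxy)-3-methoxyphenyl]-4-formyl-N-methoxy-N-methyloxolane-3-carboxamide F2. This is treated at once with 16 (1.1 equiv, THF, −78 °C). The aldehyde reacts faster than the amide, and the resulting alkoxide closes onto the amide carbonyl on acidic work-up, so the sequence returns to the route at 18.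

**Step 10.** The likely failure is slow or incomplete enzymatic acylation, because the primary hydroxyl is β-branched and flanked by two aryl-bearing carbons and the polar triol is poorly soluble in lipase-compatible solvents.
Fallback: chemical over-acylation followed by selective deacylation. It sets out from 20. Stearoyl chloride (3.5 equiv), pyridine and DMAP give the tristearate F7. Pyrrolidine (2.2 equiv, CH2Cl2, 0 °C) then cleaves the two aryl esters by aminolysis, which is far faster at a phenoxide-leaving ester than at the alkyl ester, and the sequence returns to the route at 21.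

## Further compounds

F1 | step 4 | (3S,3aR,6R,6aS)-6-[4-(benzyloxy)-3-methoxyphenyl]-3-[(1S,2R,5S)-menthyloxy]tetrahydro-1H,3H-furo[3,4-c]furan-1-one (C2 epimer of 12) | O=C1O[C@H](O[C@H]2C[C@@H](C)CC[C@@H]2C(C)C)[C@H]2CO[C@@H](c3ccc(OCc4ccccc4)c(OC)c3)[C@@H]12
F2 | step 5 | (2S,3S,4R)-2-[4-(benzyloxy)-3-methoxyphenyl]-4-formyl-N-methoxy-N-methyloxolane-3-carboxamide | O=C[C@H]1CO[C@H](c2ccc(OCc3ccccc3)c(OC)c2)[C@H]1C(=O)N(C)OC
F3 | step 8 | {(2S,3R,4R)-2-[4-(benzyloxy)-3-methoxyphenyl]-4-{[4-(benzyloxy)-3-methoxyphenyl](hydroxy)methyl}oxolan-3-yl}methanol (both carbinol epimers) | OC[C@H]1[C@@H](C(O)c2ccc(OCc3ccccc3)c(OC)c2)CO[C@@H]1c1ccc(OCc2ccccc2)c(OC)c1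
F4 | step 8 | {(2S,3R,4R)-2-[4-(benzyloxy)-3-methoxyphenyl]-4-{[4-(benzyloxy)-3-methoxyphenyl](hydroxy)methyl}oxolan-3-yl}methyl octadecanoate | CCCCCCCCCCCCCCCCCC(=O)OC[C@H]1[C@@H](C(O)c2ccc(OCc3ccccc3)c(OC)c2)CO[C@@H]1c1ccc(OCc2ccccc2)c(OC)c1
F5 | step 8 | O-benzylic imidazole-1-carbothioate of F4 | CCCCCCCCCCCCCCCCCC(=O)OC[C@H]1[C@@H](C(OC(=S)n2ccnc2)c2ccc(OCc3ccccc3)c(OC)c2)CO[C@@H]1c1ccc(OCc2ccccc2)c(OC)c1
F6 | step 8 | {(2S,3R,4R)-2-[4-(benzyloxy)-3-methoxyphenyl]-4-[4-(benzyloxy)-3-methoxybenzyl]oxolan-3-yl}methyl octadecanoate | CCCCCCCCCCCCCCCCCC(=O)OC[C@H]1[C@@H](Cc2ccc(OCc3ccccc3)c(OC)c2)CO[C@@H]1c1ccc(OCc2ccccc2)c(OC)c1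
F7 | step 10 | lariciresinol tristearate, {(2S,3R,4R)-2-[3-methoxy-4-(octadecanoyloxy)phenyl]-4-[3-methoxy-4-(octadecanoyloxy)benzyl]oxolan-3-yl}methyl octadecanoate | CCCCCCCCCCCCCCCCCC(=O)OC[C@H]1[C@@H](Cc2ccc(OC(=O)CCCCCCCCCCCCCCCCC)c(OC)c2)CO[C@@H]1c1ccc(OC(=O)CCCCCCCCCCCCCCCCC)c(OC)c1
A1 | alternative 1 | bis-acetate of the target, {(2S,3R,4R)-2-(4-acetoxy-3-methoxyphenyl)-4-(4-acetoxy-3-methoxybenzyl)oxolan-3-yl}methyl octadecanoate | CCCCCCCCCCCCCCCCCC(=O)OC[C@H]1[C@@H](Cc2ccc(OC(C)=O)c(OC)c2)CO[C@@H]1c1ccc(OC(C)=O)c(OC)c1
A2 | alternative 1 | (3R)-3-(4-acetoxy-3-methoxyphenyl)-3-(allyloxy)-2-iodopropyl octadecanoate (either configuration at the iodine-bearing carbon) | CCCCCCCCCCCCCCCCCC(=O)OCC(I)[C@H](OCC=C)c1ccc(OC(C)=O)c(OC)c1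
A3 | alternative 1 | (4-acetoxy-3-methoxyphenyl)zinc iodide | CC(=O)Oc1ccc([Zn]I)cc1OC
A4 | alternative 2 | (3R,4R,5R)-3-[4-(benzyloxy)-3-methoxybenzyl]-4-{2-[4-(benzyloxy)-3-methoxyphenyl]-1,3-dithian-2-yl}-5-[(1R,2S,5R)-menthyloxy]oxolan-2-one | O=C1O[C@@H](O[C@@H]2C[C@H](C)CC[C@H]2C(C)C)[C@H](C2(c3ccc(OCc4ccccc4)c(OC)c3)SCCCS2)[C@H]1Cc1ccc(OCc2ccccc2)c(OC)c1
A5 | alternative 2 | (5R)-5-[(1R,2S,5R)-menthyloxy]furan-2(5H)-one | O=C1C=C[C@H](O[C@@H]2C[C@H](C)CC[C@H]2C(C)C)O1
A6 | alternative 2 | 2-[4-(benzyloxy)-3-methoxyphenyl]-1,3-dithiane | COc1cc(C2SCCCS2)ccc1OCc1ccccc1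
A7 | alternative 2 | 1-(benzyloxy)-4-(bromomethyl)-2-methoxybenzene | COc1cc(CBr)ccc1OCc1ccccc1
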